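**Assumption:** the target is taken exactly as the given SMILES, i.e. (6R,7R,8R,10R,4Z) in germacrane numbering (C1 ketone, C3–O–C10 furanone bridge, C6 lactone oxygen, C8 tiglate, C12 lactone carbonyl, C13 exo-methylene); these locants are used throughout.

## Retrosynthetic overview

1. The 10-membered carbocycle is opened at C4=C5 by ring-closing metathesis (Z enforced by the ring), giving an acyclic vinyl/isopropenyl precursor; the tiglate comes from the C8 alcohol.
2. Key step: the α-methylene-γ-lactone and the free C8–OH arise together from an epoxy propiolate by Ti(III) radical epoxide opening and 5-exo-dig cyclisation (C7–C11 bond; C7 set trans, C8–O retained).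
3. The epoxy alcohol comes from Sharpless epoxidation (sets C6 and C8) of a dienol made by cross-metathesis of an allyl furanone with divinyl carbinol.
4. The furanone comes from an α'-hydroxy ynone, itself from (S)-lactic acid by Seebach dioxolanone allylation (sets C10).
5. Ring order: furanone, then lactone, then the 10-membered carbocycle.

## Route

**Step 1**
Reactants: 1, (S)-lactic acid
Product: 2, (2S,5S)-2-tert-butyl-5-methyl-1,3-dioxolan-4-one (cis)
Conditions: t-BuCHO, cat. TsOH·H2O/H2SO4, pentane, reflux (Dean–Stark); recrystallise at −78 °C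
Reagents that add atoms: pivaldehyde, CC(C)(C)C=O (temporary acetal auxiliary, removed in step 3)
Why: Acid-catalysed acetalisation (Seebach self-regeneration of stereocentres); the cis acetal is favoured and purified by crystallisation, so the lactate configuration is stored in the new acetal centre.

**Step 2**
Reactants: 2; 3, allyl bromide
Product: 4, (2S,5R)-5-allyl-2-tert-butyl-5-methyl-1,3-dioxolan-4-one
Conditions: LDA, THF, −78 °C; allyl bromide, −78 → −30 °C
Reagents that add atoms: allyl bromide (3), C=CCBr
Why: Diastereoselective enolate alkylation; the electrophile enters anti to the tert-butyl group (overall retention), which sets the quaternary centre that becomes C10 (R).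

**Step 3**
Reactants: 4; 5, 2-methylbut-1-en-3-yne
Product: 6, (6R)-6-hydroxy-2,6-dimethylnona-1,8-dien-3-yn-5-one
Conditions: 5, n-BuLi, THF, −78 °C; add 4, −78 → −40 °C; AcOH quench; then 1 M HCl, THF, rt
Reagents that add atoms: none beyond reactant 5 (C=C(C)C#C); pivaldehyde is released
Why: Acyl substitution of the acylal lactone by a lithium acetylide; the tetrahedral lithium hemiketalate survives at low temperature (mono-addition) and acid work-up collapses it with loss of pivaldehyde, leaving the quaternary centre untouched.

**Step 4**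
Reactants: 6
Product: 7, (2R)-2-allyl-2-methyl-5-(prop-1-en-2-yl)furan-3(2H)-one
Conditions: Ph3PAuCl/AgOTf (2 mol%), toluene, rt
Reagents that add atoms: none
Why: Gold-catalysed 5-endo-dig cycloisomerisation of an α'-hydroxy ynone to the 3(2H)-furanone; C10 is not involved and stays R.

**Step 5**
Reactants: 7; 8, penta-1,4-dien-3-ol (5 equiv)
Product: 9, (2R)-2-[(2E)-4-hydroxyhexa-2,5-dien-1-yl]-2-methyl-5-(prop-1-en-2-yl)furan-3(2H)-one, 1:1 mixture of C6 (carbinol) epimers
Conditions: Hoveyda–Grubbs II (5 mol%), CH2Cl2, 40 °C
Reagents that add atoms: none beyond reactant 8 (C=CC(O)C=C); ethylene is lost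
Why: E-selective olefin cross-metathesis of the unhindered allyl group with excess allylic alcohol; the conjugated isopropenyl group is unreactive and ring closure onto it would need an anti-Bredt bicycle; the C6 carbinol is formed unselectively and resolved in step 6.

**Step 6**
Reactants: 9
Product: 10, (2R)-2-{[(2R,3R)-3-[(1R)-1-hydroxyprop-2-en-1-yl]oxiran-2-yl]methyl}-2-methyl-5-(prop-1-en-2-yl)furan-3(2H)-one
Conditions: Ti(OiPr)4 (1 equiv), D-(−)-DIPT (1.2 equiv), t-BuOOH (0.55 equiv), 4 Å MS, CH2Cl2, −20 °C
Reagents that add atoms: tert-butyl hydroperoxide, CC(C)(C)OO (one oxygen)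
Why: Sharpless asymmetric epoxidation in kinetic-resolution mode; with D-(−)-DIPT only the (6R)-epimer is matched for the (E)-C7=C8 olefin and gives the anti (erythro) epoxy alcohol, fixing C6 (R) and C8 (R), while the (6S)-epimer is left behind and separated (maximum 50% yield).

**Step 7**
Reactants: 10; 11, propiolic acid
Product: 12, (1R)-1-[(2S,3R)-3-{[(2R)-2-methyl-3-oxo-5-(prop-1-en-2-yl)-2,3-dihydrofuran-2-yl]methyl}oxiran-2-yl]prop-2-en-1-yl prop-2-ynoate
Conditions: DCC, DMAP (5 mol%), CH2Cl2, −20 → 0 °C
Reagents that add atoms: none beyond reactant 11 (C#CC(=O)O)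
Why: Steglich esterification of the C6 alcohol with retention; low temperature and little DMAP limit amine addition to the ynoate (the oxirane C7 descriptor changes from R to S only because of CIP priorities).

**Step 8 (key step)**
Reactants: 12
Product: 13, (2R)-2-{(2R)-2-hydroxy-2-[(2R,3R)-4-methylidene-5-oxo-2-vinyloxolan-3-yl]ethyl}-2-methyl-5-(prop-1-en-2-yl)furan-3(2H)-one
Conditions: Cp2TiCl2 (20 mol%), Mn dust, 2,4,6-collidine·HCl, THF (5 mM), rt
Reagents that add atoms: none (two hydrogens only)
Why: Proposed new method: Cp2Ti(III)Cl opens the epoxide homolytically at C7–O (Ti–O on the less hindered C8), and the β-titanoxy C7 radical closes 5-exo-dig onto the propiolate α-carbon (C7–C11 bond); the vinyl radical is then quenched by THF or Ti(III)/collidinium to give the exo-methylene, with C8–O retained (R) and C7 set R because the ring closes with the C8 chain trans to the C6 vinyl group. The closest known reactions are Nugent–RajanBabu Ti(III) epoxide opening with 5-exo-dig cyclisation of epoxy propargyl ethers, and tin-hydride cyclisation of β-oxyalkyl radicals onto propiolate esters to give α-methylene-γ-lactones.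

**Step 9**
Reactants: 13; 14, tigloyl chloride
Product: 15, (1R)-2-[(2R)-2-methyl-3-oxo-5-(prop-1-en-2-yl)-2,3-dihydrofuran-2-yl]-1-[(2R,3R)-4-methylidene-5-oxo-2-vinyloxolan-3-yl]ethyl (2E)-2-methylbut-2-enoate
Conditions: pyridine, DMAP (cat.), CH2Cl2, 0 °C → rt
Reagents that add atoms: none beyond reactant 14 (ClC(=O)/C(C)=C/C)
Why: DMAP-catalysed acylation of the C8 alcohol with retention; prompt acylation also blocks 6,12- to 8,12-translactonisation, and 5-endo oxa-Michael addition to the methylene lactone is disfavoured.

**Step 10**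
Reactants: 15
Product: 16, atripliciolide tiglate (target)
Conditions: Hoveyda–Grubbs II (15 mol%), 1,4-benzoquinone (30 mol%), toluene (0.5 mM), 80 °C, Ar sparge
Reagents that add atoms: none (ethylene is lost)
Why: Ring-closing metathesis of the C6 vinyl group with the furanone isopropenyl group forms the trisubstituted C4=C5 bond; the double bond lies in a 9-membered oxa-bridged ring, so only the Z isomer is accessible, and no stereocentre is touched.

## Compound list

1 | (S)-lactic acid | C[C@H](O)C(=O)O | starting material
2 | (2S,5S)-2-tert-butyl-5-methyl-1,3-dioxolan-4-one | O=C1[C@H](C)O[C@H](C(C)(C)C)O1 | intermediate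
3 | allyl bromide | C=CCBr | starting material
4 | (2S,5R)-5-allyl-2-tert-butyl-5-methyl-1,3-dioxolan-4-one | O=C1[C@@](C)(CC=C)O[C@H](C(C)(C)C)O1 | intermediate
5 | 2-methylbut-1-en-3-yne | C=C(C)C#C | starting material
6 | (6R)-6-hydroxy-2,6-dimethylnona-1,8-dien-3-yn-5-one | C=C(C)C#CC(=O)[C@@](C)(CC=C)O | intermediate
7 | (2R)-2-allyl-2-methyl-5-(prop-1-en-2-yl)furan-3(2H)-one | C=C(C)C1=CC(=O)[C@@](C)(CC=C)O1 | intermediate
8 | penta-1,4-dien-3-ol | C=CC(O)C=C | starting material
9 | (2R)-2-[(2E)-4-hydroxyhexa-2,5-dien-1-yl]-2-methyl-5-(prop-1-en-2-yl)furan-3(2H)-one (1:1 carbinol epimers) | C=C(C)C1=CC(=O)[C@@](C)(C/C=C/C(O)C=C)O1 | intermediate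
10 | (2R)-2-{[(2R,3R)-3-[(1R)-1-hydroxyprop-2-en-1-yl]oxiran-2-yl]methyl}-2-methyl-5-(prop-1-en-2-yl)furan-3(2H)-one | C=C(C)C1=CC(=O)[C@@](C)(C[C@H]2O[C@@H]2[C@H](O)C=C)O1 | intermediate
11 | propiolic acid | C#CC(=O)O | starting material
12 | (1R)-1-[(2S,3R)-3-{[(2R)-2-methyl-3-oxo-5-(prop-1-en-2-yl)-2,3-dihydrofuran-2-yl]methyl}oxiran-2-yl]prop-2-en-1-yl prop-2-ynoate | C=C(C)C1=CC(=O)[C@@](C)(C[C@H]2O[C@@H]2[C@H](OC(=O)C#C)C=C)O1 | intermediate
13 | (2R)-2-{(2R)-2-hydroxy-2-[(2R,3R)-4-methylidene-5-oxo-2-vinyloxolan-3-yl]ethyl}-2-methyl-5-(prop-1-en-2-yl)furan-3(2H)-one | C=C1C(=O)O[C@H](C=C)[C@H]1[C@H](O)C[C@@]2(C)OC(C(C)=C)=CC2=O | intermediate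
14 | tigloyl chloride, (E)-2-methylbut-2-enoyl chloride | ClC(=O)/C(C)=C/C | starting material
15 | (1R)-2-[(2R)-2-methyl-3-oxo-5-(prop-1-en-2-yl)-2,3-dihydrofuran-2-yl]-1-[(2R,3R)-4-methylidene-5-oxo-2-vinyloxolan-3-yl]ethyl (2E)-2-methylbut-2-enoate | C=C1C(=O)O[C@H](C=C)[C@H]1[C@H](OC(=O)/C(C)=C/C)C[C@@]2(C)OC(C(C)=C)=CC2=O | intermediate
16 | atripliciolide tiglate | C=C1C(=O)O[C@@H]2/C=C(/C)C3=CC(=O)[C@@](C)(C[C@@H](OC(=O)/C(C)=C/C)[C@@H]12)O3 | target

## Step count and risks

Total steps: 10. Longest linear sequence: 10 (fully linear; all coupling partners are commercial).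

Steps most likely to fail:

1. **Step 8 (Ti(III) radical lactonisation).** The 5-exo-dig closure needs the disfavoured s-cis ester rotamer and attack at the ynoate α-carbon. It competes with Ti(III) trapping of the C7 radical followed by β-acyloxy elimination, with 6-endo closure, and with 1,2-vinyl shift. Fallback: replace the ester tether by a propargyl ether (NaH, propargyl bromide on 10), run the well-precedented Ti(III) epoxide/alkyne 5-exo-dig cyclisation to the 3-methylene-tetrahydrofuran, then oxidise the allylic O–CH2 (CrO3·3,5-dimethylpyrazole) to the α-methylene lactone (one extra step).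

2. **Step 10 (ring-closing metathesis).** A strained 10-membered ring with a trisubstituted, furanone-conjugated olefin may stall or oligomerise. Fallback: change the ring order. Close the carbocycle on the more flexible epoxy alcohol 10 (before the lactone exists), then carry out esterification, Ti(III) lactonisation and tigloylation on the macrocycle.

3. **Step 5 (cross-metathesis with divinyl carbinol).** Double cross-metathesis and allylic-alcohol isomerisation are possible, and the product is a 1:1 C6 mixture of which step 6 can use at most half. Fallback: cross-metathesis of 7 with acrolein to the (E)-enal, then catalyst-controlled asymmetric vinyl addition (vinylzinc with a chiral amino alcohol) to give (6R)-9 as a single epimer, so that step 6 becomes a matched, non-resolving epoxidation (one extra step).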